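**Retrosynthetic overview**

1. Working locants: ring C1 (CH–CH2OAc), C2 (C–CHO), C3, C4, C5, C6 (C–Me), C7, C8 (CHOH), C9 (CH–side chain); C10 is the side-chain methine.
2. Target ⇐ ring Weinreb amide (the CHO is unveiled last, with the acetate already in place) ⇐ ring-closing metathesis at C2=C3; this closes the only ring (nine-membered) in the penultimate step.
3. RCM triene ⇐ homopropargylic alcohol: C8 carbinol by phosphoric-acid-catalysed propargylation; E-C5=C6 and the C4–C3 arm by methylalumination/allylation of the alkyne.
4. C9–C1 bond and both stereocentres ⇐ (S)-citronellal + a Morita–Baylis–Hillman (MBH) diacetate, by dual amine-catalysed SN2′ α-allylation (key step).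
5. (S)-Citronellal ⇐ geranial by organocatalytic transfer hydrogenation (sets C10); MBH diacetate ⇐ Weinreb acrylamide + acetoxyacetaldehyde.

Assumption: geranial (pure E-citral) and 2-oxoethyl acetate are purchased; catalyst enantiomers in steps 1, 4 and 5 are assigned by analogy with the reported facial selectivities of these catalyst classes and would be inverted if the sense proved opposite.

**Step 1**
Reactants: 1, geranial [(2E)-3,7-dimethylocta-2,6-dienal]
Product: 2, (S)-citronellal [(3S)-3,7-dimethyloct-6-enal]
Conditions: Hantzsch ester (1.1 equiv), morpholinium (S)-TRIP phosphate (10 mol %), THF, rt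
Reagents that add atoms: none (the Hantzsch ester delivers only H)
Why: Iminium transfer hydrogenation under asymmetric counteranion-directed catalysis; the chiral phosphate blocks one face of the morpholine iminium so hydride sets C10 as S (the antipodal salt is the one that gives the R aldehyde from geranial), and only the conjugated C=C is reduced.

**Step 2**
Reactants: 3, N-methoxy-N-methylacrylamide; 4, 2-oxoethyl acetate (acetoxyacetaldehyde)
Product: 5, rac-2-hydroxy-3-[methoxy(methyl)carbamoyl]but-3-en-1-yl acetate
Conditions: quinuclidine (0.5 equiv), MeOH (1 equiv), neat, rt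
Reagents that add atoms: none beyond the two reactants
Why: Morita–Baylis–Hillman reaction (quinuclidine with a protic additive is the combination that makes acrylamides react); the racemic carbinol centre is erased in step 4, and any acetyl-migrated isomer converges in step 3.

**Step 3**
Reactants: 5; 6, acetic anhydride
Product: 7, rac-3-[methoxy(methyl)carbamoyl]but-3-ene-1,2-diyl diacetate
Conditions: Ac2O, pyridine, DMAP (cat.), CH2Cl2, 0 °C to rt
Reagents that add atoms: acetic anhydride, CC(=O)OC(C)=O
Why: Exhaustive O-acetylation installs the allylic leaving group and, in the same operation, the primary acetate that is carried unchanged to the target.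

**Step 4 (key step)**
Reactants: 2 (1.5 equiv); 7
Product: 8, (2R,3R,4S)-3-formyl-2-{1-[methoxy(methyl)carbamoyl]ethenyl}-4,8-dimethylnon-7-en-1-yl acetate
Conditions: (S)-α,α-diphenylprolinol TMS ether (20 mol %), DABCO (30 mol %), CH2Cl2, 0 °C to rt
Reagents that add atoms: none (AcOH is lost)
Why: Proposed new method: enamine/Lewis-base dual catalysis in which DABCO adds SN2′ to 7 and expels the secondary acetate to give an achiral allyl-ammonium enamide, the E-enamine of 2 (one face blocked by the CPh2OTMS group) then adds to C1 through a synclinal approach and DABCO is eliminated (second SN2′), forming C9–C1 and leaving the C2=CH2 acrylamide; enamine-face control sets C9 (R) and the syn topicity familiar from enamine–nitroalkene Michael additions (side-chain branch and CH2OAc syn) sets C1 (R); the closest known reactions are the amine-catalysed SN2′ α-alkylation of aldehydes with 2-(bromomethyl)acrylates (no second stereocentre) and Lewis-base-catalysed allylic alkylation of MBH carbonates with stabilised carbon nucleophiles, whereas a γ-alkyl, acrylamide-type electrophile creating two adjacent stereocentres with an aldehyde donor is untested.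

**Step 5**
Reactants: 8; 9, allenylboronic acid pinacol ester
Product: 10, (2R,3R,4S)-3-[(1S)-1-hydroxybut-3-yn-1-yl]-2-{1-[methoxy(methyl)carbamoyl]ethenyl}-4,8-dimethylnon-7-en-1-yl acetate
Conditions: 9 (1.5 equiv), (S)-TRIP phosphoric acid (10 mol %), 4 Å MS, toluene, 0 °C
Reagents that add atoms: allenylboronic acid pinacol ester, C=C=CB1OC(C)(C)C(C)(C)O1 (delivers the propargyl C3H3 unit)
Why: Chiral phosphoric-acid-catalysed propargylation (SE2′ through a six-membered chair with the acid H-bonded to the boronate oxygen); catalyst-controlled Si-face attack sets C8 (S), which is needed because simple Felkin addition to this doubly α-branched aldehyde is expected to be weak and probably favours the C8 epimer, and the metal-free conditions leave acrylamide, acetate and alkenes untouched.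

**Step 6**
Reactants: 10; 11, trimethylaluminium; 12, allyl bromide
Product: 13, (2R,3R,4S)-3-[(1S,3E)-1-hydroxy-3-methylhepta-3,6-dien-1-yl]-2-{1-[methoxy(methyl)carbamoyl]ethenyl}-4,8-dimethylnon-7-en-1-yl acetate
Conditions: Me3Al (4 equiv), Cp2ZrCl2 (0.5 equiv), H2O (1 equiv), CH2Cl2, −23 °C; then allyl bromide (3 equiv), Pd(PPh3)4 (5 mol %), THF, 0 °C to rt
Reagents that add atoms: trimethylaluminium, C[Al](C)C (CH3); allyl bromide, C=CCBr (allyl)
Why: Negishi Zr-catalysed syn-methylalumination of the terminal alkyne (Me to the internal carbon) followed by Pd-catalysed alkenylalane–allyl coupling with retention gives the E-trisubstituted C5=C6 alkene and the skipped diene in one pot; the water-accelerated low-temperature variant is chosen so that the acetate and Weinreb amide meet only poorly nucleophilic Me3Al briefly.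

**Step 7**
Reactants: 13
Product: 14, (1E,4E,7S,8R,9R)-9-(acetoxymethyl)-7-hydroxy-N-methoxy-N,5-dimethyl-8-[(2S)-6-methylhept-5-en-2-yl]cyclonona-1,4-diene-1-carboxamide
Conditions: Hoveyda–Grubbs II (15 mol %, two portions), 1,4-benzoquinone (20 mol %), toluene (1 mM), 80 °C
Reagents that add atoms: none (ethylene is lost)
Why: Ring-closing metathesis between the terminal vinyl group and the 1,1-disubstituted acrylamide alkene closes the nine-membered ring; with the E-C5=C6 alkene already in the ring, the new C2=C3 bond can only form ring-cis, which is the required geometry (carbonyl trans to C4).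

**Step 8**
Reactants: 14
Product: 15, hydroxyacetyldictyolal {[(1R,2R,3S,5E,8E)-9-formyl-3-hydroxy-5-methyl-2-[(2S)-6-methylhept-5-en-2-yl]cyclonona-5,8-dien-1-yl]methyl acetate}
Conditions: Cp2Zr(H)Cl (3 equiv), THF, rt, 20 min; then SiO2/H2O
Reagents that add atoms: none
Why: Schwartz-reagent reduction of the Weinreb amide via a zirconated hemiaminal that releases the aldehyde only on work-up; the acetate, the free hydroxyl (consumes one equivalent) and the trisubstituted alkenes are unaffected, and the enal appears only after the acetate is in place, which avoids the hydroxy-enal/lactol problem.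

**Compound list**

1 | geranial | CC(C)=CCC/C(C)=C/C=O | starting material
2 | (S)-citronellal | O=CC[C@@H](C)CCC=C(C)C | intermediate
3 | N-methoxy-N-methylacrylamide | C=CC(=O)N(C)OC | starting material
4 | 2-oxoethyl acetate | CC(=O)OCC=O | starting material
5 | rac-2-hydroxy-3-[methoxy(methyl)carbamoyl]but-3-en-1-yl acetate | CC(=O)OCC(O)C(=C)C(=O)N(C)OC | intermediate
6 | acetic anhydride | CC(=O)OC(C)=O | starting material
7 | rac-3-[methoxy(methyl)carbamoyl]but-3-ene-1,2-diyl diacetate | CC(=O)OCC(OC(C)=O)C(=C)C(=O)N(C)OC | intermediate
8 | (2R,3R,4S)-3-formyl-2-{1-[methoxy(methyl)carbamoyl]ethenyl}-4,8-dimethylnon-7-en-1-yl acetate | CC(=O)OC[C@@H](C(=C)C(=O)N(C)OC)[C@H](C=O)[C@@H](C)CCC=C(C)C | intermediate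
9 | allenylboronic acid pinacol ester | C=C=CB1OC(C)(C)C(C)(C)O1 | starting material
10 | homopropargylic alcohol (8S; name as in step 5) | CC(=O)OC[C@@H](C(=C)C(=O)N(C)OC)[C@H]([C@@H](O)CC#C)[C@@H](C)CCC=C(C)C | intermediate
11 | trimethylaluminium | C[Al](C)C | starting material
12 | allyl bromide | C=CCBr | starting material
13 | RCM precursor with E-skipped diene (name as in step 6) | CC(=O)OC[C@@H](C(=C)C(=O)N(C)OC)[C@H]([C@@H](O)C/C(C)=C/CC=C)[C@@H](C)CCC=C(C)C | intermediate
14 | nine-membered ring Weinreb amide (name as in step 7) | CC(=O)OC[C@H]1/C(C(=O)N(C)OC)=C\C/C=C(\C)C[C@H](O)[C@@H]1[C@@H](C)CCC=C(C)C | intermediate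
15 | hydroxyacetyldictyolal | CC(=O)OC[C@H]1/C(C=O)=C\C/C=C(\C)C[C@H](O)[C@@H]1[C@@H](C)CCC=C(C)C | target

**Totals**

Total steps: 8. Longest linear sequence: 7 (steps 2, 3, 4, 5, 6, 7, 8).

**Three steps most likely to fail**

1. **Step 4 (proposed new dual-catalytic SN2′ allylation).** Risks are low reactivity of the acrylamide-type allyl-ammonium, linear (α-attack) regioisomer, and insufficient syn/anti control. Fallback (known chemistry): form C9–C1 by an Ireland–Claisen rearrangement instead. Oxidise 2 to (S)-citronellic acid, esterify with a 2-substituted (E)-4-silyloxybut-2-en-1-ol, and rearrange the silyl ketene acetal (KHMDS, TMSCl) through a chair transition state to set C9/C1 and the C2=CH2 unit. Then convert acid to aldehyde and rejoin at step 5; this costs extra redox and protecting-group steps.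

2. **Step 7 (RCM to the nine-membered ring).** Risks are metathesis onto the side-chain prenyl alkene (11-membered ring or truncation), dimerisation, and the sluggish hindered acrylamide alkene. Fallback: change the ring-closing bond to C4–C5 by B-alkyl Suzuki–Miyaura macrocyclisation, a type of ring closure that has been used for E-cyclononenes of this family. This needs the E-vinyl iodide (quench the step-6 alane with I2) and a 9-BBN adduct of a C3=C4 vinyl group carried on sp3 C2, with C2=C3 introduced afterwards by α-selenation/selenoxide elimination.

3. **Step 6 (one-pot methylalumination/allylation).** Risks are Me3Al or the C8 aluminium alkoxide attacking or migrating the acetate, lactonisation onto the amide, and incomplete allyl coupling. Fallback: deliver the whole C3–C7 unit in one step by α-selective, geometry-retentive addition of preformed (E)-2-methylhexa-2,5-dienylbarium chloride to aldehyde 8 at −78 °C (replacing steps 5 and 6). If the C8 epimer predominates, correct it by Dess–Martin oxidation and Felkin-selective hydride reduction.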